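**Small charge.** Start from the free catalyst: 0.25 mM against 5.0 mM of solid substrate. Each catalyst has to turn many times, and the target at the end counts its turns before it is lost. The four new flasks differ in the gap between the two reagent portions.

| flask | solid substrate | reagent | capture agent | free catalyst | remark | time |
|---|---|---|---|---|---|---|
| epsilon | 5 mM | 12.5 mM (in portions, 2) | 1 mM | 0.25 mM | run made earlier; portions every 5.0 s |  |
| eta | 5 mM | 12.5 mM (in portions, 2) | 2.2 mM | 0.25 mM | run made earlier; portions every 5.0 s |  |
| north-west | 5.0 mM | 12.5 mM (in portions, 2) | 1.50 mM | 0.25 mM | the portions of reagent follow each other after 5.0 s, the first at the start | 2.5 min |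
| north-east | 5.0 mM | 12.5 mM (in portions, 2) | 1.50 mM | 0.25 mM | the portions of reagent follow each other after 8.0 s, the first at the start | 2.5 min |
| west | 5.0 mM | 12.5 mM (in portions, 2) | 1.50 mM | 0.25 mM | the portions of reagent follow each other after 12 s, the first at the start | 2.5 min |
| south | 5.0 mM | 12.5 mM (in portions, 2) | 1.50 mM | 0.25 mM | the portions of reagent follow each other after 15 s, the first at the start | 2.5 min |

| run | time / s | target / % | solid substrate / % |
|---|---|---|---|
| epsilon | 15.0 | 13.6 | 31.0 |
| epsilon | 40.0 | 34.4 | 11.4 |
| epsilon | 80.0 | 52.9 | 1.1 |
| epsilon | 120 | 58.5 | 0 |
| eta | 15.0 | 12.2 | 32.4 |
| eta | 40.0 | 22.1 | 21.6 |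
| eta | 80.0 | 27.9 | 16.6 |
| eta | 120 | 29.0 | 15.9 |

(standard deviation of a reading: 1 percentage point)

1. amount of target at the end, in percent of the solid substrate charged for north-west, north-east, west, south, in this order
2. the course of these numbers from the first flask to the last (rises all the way / rises, then falls / falls all the way / hardly changes / falls, then rises)

- as a solid, counted per litre of solution: solid substrate
- candidate steps: reagent + free catalyst <-> catalyst intermediate A; starting material + catalyst intermediate A -> catalyst intermediate B; catalyst intermediate B -> free catalyst + target; catalyst intermediate A + capture agent -> trapped intermediate; solid substrate <-> starting material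
- at the start none of the solid substrate is in solution
- "hardly changes" means that all values lie within two and a half points (for a concentration: within two and a half percent of the largest)

**The fork.** The candidate steps put catalyst intermediate A at a fork. With starting material it goes on to one turn; with capture agent it leaves the round as trapped intermediate. So turns per catalyst lost go as [starting material] over [capture agent], and reagent stands in neither arm. Its portions change how much intermediate A stands, but the split at a given moment has no reagent in it.

**First rung.** Subtract target and solid from the whole in eta: 55.4 % is in solution at 15.0 s and 55.1 % at 120 s. Read [starting material] as level from the first reading on, while solid lasts.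

**Second rung.** The distance of eta's target from its last reading shrinks with a time of 21.8 s, a rough reading of how long catalyst lasts there, since the smaller distance is 1.1 percentage points against a scatter of 1 point. Scale it to the new [capture agent] and it becomes 32.9 s, still shorter than 2.5 min. Even a gap of 15 s is shorter than the reading from eta.

**Same rung.** Capture agent loses one unit per catalyst lost, so over that same time it falls from 1.50 mM towards 1.25 mM. Replace that curve by its mean, 1.38 mM; the exact sum differs by 0.277 %.

**The budget.** Eta still holds 15.9 % of solid at the last reading and has made 5.80 turns per catalyst. That gives 12.0 mM for the fork budget, the turns per catalyst times the mean [capture agent] at level [starting material]. This is a selectivity factor times that level, and it carries the scatter of the reading. Divide by the new mean and expect 43.8 % of target at each gap, a flat row. Target and level then add up to 98.9 %, so by this reckoning solid lasts about as long as target forms.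

**The result.** The forecast gave 43.5 %, 44.5 %, 45.5 % and 46 %, course rises all the way, holding that “A longer interval should therefore save some catalyst”. The flasks give 44.2 %, 44.3 %, 44.3 % and 44.3 %: hardly changes.

    reagent + free catalyst ⇌ catalyst intermediate A (K = 5810 M⁻¹, k = 45.0 M⁻¹ s⁻¹)
    starting material + catalyst intermediate A → catalyst intermediate B (k = 300 M⁻¹ s⁻¹)
    catalyst intermediate B → free catalyst + target (k = 1.78 s⁻¹)
    catalyst intermediate A + capture agent → trapped intermediate (k = 64.0 M⁻¹ s⁻¹)
    solid substrate ⇌ starting material, rate k5*(cs5 - [starting material]) while solid is left; crystals form when [starting material] > cs5 (solubility = 2.80 mM, k = 0.540 s⁻¹)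

**The stop.** In north-west the fork's losing arm holds the target down: without that step the flask reaches 99.8 % instead of 44.2 %. There the trapped intermediate holds 97.6 % of the catalyst at 2.50 min. Put back into the budget, north-west gives 12.2 mM, and south, with its gap of 15 s, gives 12.2 mM.

The numbers in the tables were generated by integration for an exercise.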